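**Plan**
Rings: A = 2,4-dihydroxybenzoyl ring. B = phenol ring of the same dihydrochalcone unit, one half of the biaryl. C = acylresorcinol ring of the second unit, the other half of the biaryl. D = terminal 4-hydroxyphenyl ring.
Retrosynthetic cuts, in order: five O–benzyl bonds; the bond between the ring A ketone carbon and its α-CH2 (giving a salicylaldehyde and a vinylarene); the biaryl bond C3(B)–C5(C); the ring C–acyl bond.
Enabling feature: the C2 hydroxyl of ring A sits ortho to the ketone carbon. At the aldehyde oxidation level this oxygen and the formyl C–H hold rhodium in a five-membered chelate, so the C–H bond can add across a vinyl group on ring B with no activating group on either carbon.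
Forward order: ring C is acylated with the ring D acid, ring B is made as a bromostyrene, and B and C are joined by borylation/Suzuki coupling. Ring A is attached last by hydroacylation, followed by one global debenzylation.
Stereochemistry: the target has no stereocentre, and no step of the route creates one.

Key step: step 6

Assumption: the B–C axis carries only two ortho oxygens and two ortho hydrogens, so it is treated as freely rotating. This agrees with the SMILES, which holds no stereodescriptor.

Step 1
Reactants: 1 4-bromoresorcinol (4-bromobenzene-1,3-diol); 2 3-(4-hydroxyphenyl)propanoic acid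
Product: 3 1-(5-bromo-2,4-dihydroxyphenyl)-3-(4-hydroxyphenyl)propan-1-one
Conditions: BF3·OEt2 (as solvent), 85 °C; then aq. NaOAc
Reagents that add atoms: none
Why: Friedel–Crafts (Nencki-type) acylation of a resorcinol by a free acid in BF3·OEt2, in which C6 of 1 is the only unhindered position ortho/para to both hydroxyls, the much less activated ring D of 2 should not compete, and boron chelation of the new ortho-hydroxy ketone should stop the reaction at monoacylation.

Step 2
Reactants: 3 1-(5-bromo-2,4-dihydroxyphenyl)-3-(4-hydroxyphenyl)propan-1-one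
Product: 4 1-[2,4-bis(benzyloxy)-5-bromophenyl]-3-[4-(benzyloxy)phenyl]propan-1-one
Conditions: BnBr (3.6 equiv), K2CO3, DMF, 70 °C
Reagents that add atoms: benzyl bromide, BrCc1ccccc1
Why: Williamson etherification of all three phenols, with heating in DMF sufficient to alkylate the hydrogen-bonded C2 hydroxyl as well and K2CO3 too weak to enolise the ketone.

Step 3
Reactants: 5 3-bromo-4-hydroxybenzaldehyde
Product: 6 4-(benzyloxy)-3-bromobenzaldehyde
Conditions: BnBr, K2CO3, DMF, rt to 50 °C
Reagents that add atoms: benzyl bromide, BrCc1ccccc1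
Why: Williamson etherification, which masks the ring B phenol so that it neither quenches the ylide of step 4 nor offers a second acidic O–H in step 6.

Step 4
Reactants: 6 4-(benzyloxy)-3-bromobenzaldehyde
Product: 7 1-(benzyloxy)-2-bromo-4-ethenylbenzene
Conditions: Ph3PCH3Br, KOtBu, THF, 0 °C to rt
Reagents that add atoms: methyltriphenylphosphonium bromide, C[P+](c1ccccc1)(c1ccccc1)c1ccccc1.[Br-]
Why: Wittig methylenation of an aromatic aldehyde with the non-stabilised ylide, to which the aryl bromide and the benzyl ether are inert.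

Step 5
Reactants: 4 1-[2,4-bis(benzyloxy)-5-bromophenyl]-3-[4-(benzyloxy)phenyl]propan-1-one; 7 1-(benzyloxy)-2-bromo-4-ethenylbenzene
Product: 9 1-[2',4,6-tris(benzyloxy)-5'-ethenyl[1,1'-biphenyl]-3-yl]-3-[4-(benzyloxy)phenyl]propan-1-one, via pinacol boronate 8 (not isolated)
Conditions: B2pin2 (1.05 equiv), Pd(dppf)Cl2 (3 mol %), KOAc, 1,4-dioxane, 90 °C; then 7, aq. K3PO4, 80 °C
Reagents that add atoms: bis(pinacolato)diboron, CC1(C)OB(OC1(C)C)B1OC(C)(C)C(C)(C)O1 (its boryl group is held by 8 only)
Why: Miyaura borylation of the bromide that bears no alkene, followed in the same flask by Suzuki–Miyaura coupling with bromostyrene 7, where transmetalation in aqueous phosphate should outrun Heck-type insertion of the vinyl group and a biaryl with only two ortho alkoxy groups lies well within the steric range of the method.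

Step 6
Reactants: 9 1-[2',4,6-tris(benzyloxy)-5'-ethenyl[1,1'-biphenyl]-3-yl]-3-[4-(benzyloxy)phenyl]propan-1-one; 10 4-(benzyloxy)-2-hydroxybenzaldehyde
Product: 11 1-[2',4,6-tris(benzyloxy)-5'-{3-[4-(benzyloxy)-2-hydroxyphenyl]-3-oxopropyl}[1,1'-biphenyl]-3-yl]-3-[4-(benzyloxy)phenyl]propan-1-one
Conditions: 10 (1.5 equiv), [Rh(cod)Cl]2 (2.5 mol %), rac-(1,1'-binaphthalene-2,2'-diyl) N,N-diisopropylphosphoramidite (10 mol %), K3PO4 (15 mol %), trace BHT, 1,4-dioxane, 80 °C, Ar
Reagents that add atoms: none
Why: Phosphate-assisted exchange places the C2 phenoxide oxygen of 10 on monovalent rhodium, the neighbouring formyl C–H adds oxidatively to give a five-membered O,C-chelated acyl hydride of trivalent rhodium that is held too rigidly to decarbonylate, the vinyl group of 9 coordinates and inserts into Rh–H, and C–C reductive elimination joins the acyl carbon to the terminal CH2 before proton exchange with fresh 10 releases 11. The closest known reaction type is the rhodium-catalysed, phenoxide-chelation-assisted intermolecular hydroacylation of terminal alkenes with salicylaldehydes, which is linear-selective with bulky monodentate phosphoramidite ligands. No ring of the product is closed (the only ring involved is the transient rhodacycle) and no stereocentre is created. The selectivity needed is regiochemical, acyl to CH2 and hydrogen to the benzylic carbon: hydride insertion is reversible, so the outcome is settled at reductive elimination, which should be faster from the unhindered primary alkyl than from the secondary benzylic alkyl inside the crowded ligand–chelate pocket, and in 9 the only oxygen of ring B lies para to the vinyl group and is benzylated, so no second chelate can pull the alkene into the branched orientation. Chemoselectivity is secured by design, since the pair 9/10 holds a single formyl group and a single free hydroxyl, both on ring A, while the ketone, the benzyl ethers and the biaryl of 9 are spectators toward monovalent rhodium. The step is fully atom-economical and should deliver the complete carbon skeleton at the final oxidation level.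

Step 7
Reactants: 11 1-[2',4,6-tris(benzyloxy)-5'-{3-[4-(benzyloxy)-2-hydroxyphenyl]-3-oxopropyl}[1,1'-biphenyl]-3-yl]-3-[4-(benzyloxy)phenyl]propan-1-one
Product: 12 1-[5'-[3-(2,4-dihydroxyphenyl)-3-oxopropyl]-2',4,6-trihydroxy[1,1'-biphenyl]-3-yl]-3-(4-hydroxyphenyl)propan-1-one (CID44566750)
Conditions: H2 (1 atm), 10 % Pd/C, THF/MeOH, rt
Reagents that add atoms: none
Why: Catalytic hydrogenolysis of five benzyl aryl ethers, in which both ketones are conjugated to ortho/para oxygen donors (vinylogous esters) and should resist reduction at 1 atm and room temperature if hydrogen uptake is monitored.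

**Compound list**
1 | 4-bromoresorcinol | Oc1ccc(Br)c(O)c1 | starting material
2 | 3-(4-hydroxyphenyl)propanoic acid | OC(=O)CCc1ccc(O)cc1 | starting material
3 | 1-(5-bromo-2,4-dihydroxyphenyl)-3-(4-hydroxyphenyl)propan-1-one | O=C(CCc1ccc(O)cc1)c1cc(Br)c(O)cc1O | intermediate
4 | 1-[2,4-bis(benzyloxy)-5-bromophenyl]-3-[4-(benzyloxy)phenyl]propan-1-one | O=C(CCc1ccc(OCc2ccccc2)cc1)c1cc(Br)c(OCc2ccccc2)cc1OCc1ccccc1 | intermediate
5 | 3-bromo-4-hydroxybenzaldehyde | O=Cc1ccc(O)c(Br)c1 | starting material
6 | 4-(benzyloxy)-3-bromobenzaldehyde | O=Cc1ccc(OCc2ccccc2)c(Br)c1 | intermediate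
7 | 1-(benzyloxy)-2-bromo-4-ethenylbenzene | C=Cc1ccc(OCc2ccccc2)c(Br)c1 | intermediate
8 | 1-[2,4-bis(benzyloxy)-5-(4,4,5,5-tetramethyl-1,3,2-dioxaborolan-2-yl)phenyl]-3-[4-(benzyloxy)phenyl]propan-1-one (not isolated) | O=C(CCc1ccc(OCc2ccccc2)cc1)c1cc(B2OC(C)(C)C(C)(C)O2)c(OCc2ccccc2)cc1OCc1ccccc1 | intermediate
9 | 1-[2',4,6-tris(benzyloxy)-5'-ethenyl[1,1'-biphenyl]-3-yl]-3-[4-(benzyloxy)phenyl]propan-1-one | C=Cc1ccc(OCc2ccccc2)c(-c2cc(C(=O)CCc3ccc(OCc4ccccc4)cc3)c(OCc3ccccc3)cc2OCc2ccccc2)c1 | intermediate
10 | 4-(benzyloxy)-2-hydroxybenzaldehyde | O=Cc1ccc(OCc2ccccc2)cc1O | starting material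
11 | 1-[2',4,6-tris(benzyloxy)-5'-{3-[4-(benzyloxy)-2-hydroxyphenyl]-3-oxopropyl}[1,1'-biphenyl]-3-yl]-3-[4-(benzyloxy)phenyl]propan-1-one | O=C(CCc1ccc(OCc2ccccc2)c(-c2cc(C(=O)CCc3ccc(OCc4ccccc4)cc3)c(OCc3ccccc3)cc2OCc2ccccc2)c1)c1ccc(OCc2ccccc2)cc1O | intermediate
12 | 1-[5'-[3-(2,4-dihydroxyphenyl)-3-oxopropyl]-2',4,6-trihydroxy[1,1'-biphenyl]-3-yl]-3-(4-hydroxyphenyl)propan-1-one | O=C(CCc1ccc(O)c(-c2cc(C(=O)CCc3ccc(O)cc3)c(O)cc2O)c1)c1ccc(O)cc1O | target

Total step count: 7. Longest linear sequence: 5 steps (1, 2, 5, 6, 7; the branch 3, 4, 5, 6, 7 is equally long).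

**Steps most likely to fail**

Step 6. Vinylarenes are the most demanding terminal alkenes for linear selectivity, because the alkene may insert in the branched sense through an η3-benzyl rhodium species. The acyl hydride may also lose CO and deactivate the catalyst, and the styrene may oligomerise on long heating.
The fallback sets out from 9 and comes back to the route at 12. It forms the same C–C bond by a 1,3-dipolar cycloaddition whose regiochemistry is dependable for monosubstituted alkenes.
Commercial 2,4-bis(benzyloxy)benzaldehyde is condensed with aqueous hydroxylamine to (E)-2,4-bis(benzyloxy)benzaldehyde oxime F1. Oxidation with aqueous NaOCl in CH2Cl2 in the presence of 9 generates 2,4-bis(benzyloxy)benzonitrile oxide F2. Its carbon adds to the terminal CH2 and its oxygen to the benzylic carbon, giving the racemic 3,5-diaryl-4,5-dihydroisoxazole F3.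
N–O hydrogenolysis with imine hydrolysis (H2, Raney Ni, B(OH)3, THF/MeOH/H2O) should give the racemic β-hydroxy ketone F4. Hydrogenation over Pd/C with a trace of HCl should then remove the benzylic hydroxyl, which is activated by the para oxygen, together with the six benzyl groups. This erases the temporary stereocentre and arrives at 12.

Step 5. Heck-type arylation of the vinyl group, protodeboronation of the electron-rich boronate, and homocoupling caused by residual diboron may all erode the coupling.
The fallback sets out from 4 and 6 and comes back at 9. It installs the alkene only after the biaryl bond exists.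
Boronate 8, generated from 4 as before, is coupled with aldehyde 6 under the same Suzuki–Miyaura conditions. This gives the keto aldehyde 2',4,6-tris(benzyloxy)-5-{3-[4-(benzyloxy)phenyl]propanoyl}[1,1'-biphenyl]-5'-carbaldehyde F5.
One equivalent of Ph3P=CH2 at −78 to 0 °C should then methylenate the aldehyde in preference to the hindered, enolisable aryl ketone and give 9.

Step 1. Loss or migration of bromine in the hot acidic medium, O-acylation in place of C-acylation, and self-acylation of 2 may intervene.
The fallback sets out from 2 and comes back at 4. It brings the halogen in after the acylation.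
Acid 2 and resorcinol are condensed in BF3·OEt2 to 1-(2,4-dihydroxyphenyl)-3-(4-hydroxyphenyl)propan-1-one F6. Two equivalents of BnBr with K2CO3 in refluxing acetone leave the chelated hydroxyl free and give 1-[4-(benzyloxy)-2-hydroxyphenyl]-3-[4-(benzyloxy)phenyl]propan-1-one F7.
NBS in MeCN at 0 °C should brominate para to the free hydroxyl, on the doubly activated ring C rather than ring D. The product is 1-[4-(benzyloxy)-5-bromo-2-hydroxyphenyl]-3-[4-(benzyloxy)phenyl]propan-1-one F8. A last benzylation (BnBr, K2CO3, DMF, 70 °C) gives 4.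

**Further compounds**
F1 | step 6 | (E)-2,4-bis(benzyloxy)benzaldehyde oxime | O/N=C/c1ccc(OCc2ccccc2)cc1OCc1ccccc1
F2 | step 6 | 2,4-bis(benzyloxy)benzonitrile oxide | [O-][N+]#Cc1ccc(OCc2ccccc2)cc1OCc1ccccc1
F3 | step 6 | racemic 1-[2',4,6-tris(benzyloxy)-5'-{3-[2,4-bis(benzyloxy)phenyl]-4,5-dihydroisoxazol-5-yl}[1,1'-biphenyl]-3-yl]-3-[4-(benzyloxy)phenyl]propan-1-one | O1N=C(c2ccc(OCc3ccccc3)cc2OCc2ccccc2)CC1c1ccc(OCc2ccccc2)c(-c2cc(C(=O)CCc3ccc(OCc4ccccc4)cc3)c(OCc3ccccc3)cc2OCc2ccccc2)c1
F4 | step 6 | racemic 1-[2',4,6-tris(benzyloxy)-5'-{3-[2,4-bis(benzyloxy)phenyl]-1-hydroxy-3-oxopropyl}[1,1'-biphenyl]-3-yl]-3-[4-(benzyloxy)phenyl]propan-1-one | O=C(CC(O)c1ccc(OCc2ccccc2)c(-c2cc(C(=O)CCc3ccc(OCc4ccccc4)cc3)c(OCc3ccccc3)cc2OCc2ccccc2)c1)c1ccc(OCc2ccccc2)cc1OCc1ccccc1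
F5 | step 5 | 2',4,6-tris(benzyloxy)-5-{3-[4-(benzyloxy)phenyl]propanoyl}[1,1'-biphenyl]-5'-carbaldehyde | O=Cc1ccc(OCc2ccccc2)c(-c2cc(C(=O)CCc3ccc(OCc4ccccc4)cc3)c(OCc3ccccc3)cc2OCc2ccccc2)c1
F6 | step 1 | 1-(2,4-dihydroxyphenyl)-3-(4-hydroxyphenyl)propan-1-one | O=C(CCc1ccc(O)cc1)c1ccc(O)cc1O
F7 | step 1 | 1-[4-(benzyloxy)-2-hydroxyphenyl]-3-[4-(benzyloxy)phenyl]propan-1-one | O=C(CCc1ccc(OCc2ccccc2)cc1)c1ccc(OCc2ccccc2)cc1O
F8 | step 1 | 1-[4-(benzyloxy)-5-bromo-2-hydroxyphenyl]-3-[4-(benzyloxy)phenyl]propan-1-one | O=C(CCc1ccc(OCc2ccccc2)cc1)c1cc(Br)c(OCc2ccccc2)cc1O
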